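The data come from a simulation for an exercise; the scatter is artificial.

At 6.0 min, the time of reading, these flasks are compared for double product, taken here as substrate that has taken up partner twice.

| setting | elm | maple | cedar | red | blue | green | teal |
|---|---|---|---|---|---|---|---|
| substrate | 20 mM | 20 mM | 20 mM | 20 mM (fed, over 5.0 min) | 20 mM (fed, over 5.0 min) | 20 mM | 20 mM |
| partner | 40 mM | 40 mM | 40 mM | 40.0 mM | 40.0 mM | 40.0 mM (fed, over 5.0 min) | 40.0 mM |
| capture agent | 6 mM | 3 mM | 4.5 mM | 6.00 mM | 6.00 mM | 6.00 mM | 6.00 mM |
| temperature | 30 °C | 41 °C | 30 °C | 35 °C |  | 35 °C | 35 °C |
| remark | run made earlier | run made earlier | run made earlier | all else is in the flask from the start; the feed brings no volume worth counting | the addition at −5 °C, then warmed to 35 °C; the feed brings no volume worth counting | all else is in the flask from the start; the feed brings no volume worth counting | everything together at the start |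
| time |  |  |  | 6.0 min | 6.0 min | 6.0 min | 6.0 min |

| elm: time / min | elm: double product / % | maple: time / min | maple: double product / % | cedar: time / min | cedar: double product / % |
|---|---|---|---|---|---|
| 0.833 | 58.9 | 1.33 | 79.9 | 0.667 | 54.3 |
| 2.00 | 75.9 | 2.50 | 84.4 | 1.50 | 72.0 |
| 4.00 | 78.8 | 4.00 | 88.6 | 3.00 | 79.5 |
| 6.00 | 80.4 | 5.00 | 88.4 | 5.00 | 81.6 |

(scatter of a reading: 1 percentage point)

- the flask that comes out highest in amount of double product, in percent of the substrate charged, or "all alike" when all lie within 1.5 percentage points (red / blue / green / teal / all alike)
- double product at the end, in percent of the substrate charged, red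
- double product at the end, in percent of the substrate charged, blue
- double product at the end, in percent of the substrate charged, green
- double product at the end, in percent of the substrate charged, teal



The bench rule treats partner as constant, so that substrate goes pseudo-first-order and double product climbs exponentially to a plateau. In the elm run, taking the last reading of 80.4% as the plateau and the first of 58.9% at 0.833 min, the rule gives a lifetime, as a reading at 30 °C, of 0.632 min. It then expects 77.0% at 2.00 min, where 75.9% was read, a gap of 1.1 percentage points beside a scatter of 1 point.

The border of the rule is one ratio, 1.00 in these flasks: the partner cover, partner charged over twice the substrate charged. The rule needs a cover far above one. At this cover partner falls along with substrate, the rate follows the partner concentration, and the lifetime stretches as partner goes.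

The reckoning here therefore commits to an order, not to a figure for each flask. Teal, charged as elm but warmer, belongs near the elm reading of 80.4%. In red and blue the last portion of substrate enters at 5.0 min, so that portion has 1.00 min, or 1.58 elm lifetimes, against 6.0 min for the substrate of teal, and these two flasks are placed below teal. In green the partner is fed, so the cover counted on partner fed so far stands under one for 5.0 min of the 6.0 min, and green is placed below teal on that count.

The forecast also puts teal highest, at 81%, with red at 75%, blue at 69% and green at 61%, saying of green that “partner is starved”.

The flasks give teal highest at 81.1%, with red at 71.5%, blue at 71.5% and green at 69.4%, which is 8.4 points above the forecast.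

    substrate + partner → first product + by-product (k = 2.09 M⁻¹ s⁻¹, Ea = 47.0 kJ mol⁻¹)
    partner + first product → double product + by-product (k = 4.92 M⁻¹ s⁻¹, Ea = 59.0 kJ mol⁻¹)
    partner + double product → triple product + by-product (k = 0.0394 M⁻¹ s⁻¹, Ea = 53.0 kJ mol⁻¹)
    first product + capture agent → trapped intermediate (k = 1.85 M⁻¹ s⁻¹, Ea = 41.0 kJ mol⁻¹)
    (constants at 35 °C)

Teal, at a cover of 1.00, keeps 5.38% of its partner at 6.00 min, far from the constant level the rule assumed. The neighbour with 50 mM of substrate, otherwise teal, has a cover of 0.400, so its double product can reach at most 40.0% of the substrate charged. That neighbour holds 27.7% at 6.00 min, with partner at 0% of its charge and substrate at 48.0%.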